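**Retrosynthetic overview**
- The right-hand dihydropyran is cut at its CH2–CH(O) bond and at its O–C(tropolone) bond. Both form together when a 2-(tropolonyl)ethylzinc adds to a dienal that already carries the complete left half, and the new alkoxide closes onto the ring.
- Enabling feature: in each cyclohepta[b]pyran the pyran oxygen sits on the tropolone carbon β to the ring carbonyl (O=C–CH=C–O, a vinylogous ester), and the CH2CH2 arm sits on the neighbouring ring carbon. A methoxy group at the first position is therefore a leaving group for addition–elimination, and a bromine at the second is the handle for the carbon arm.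
- Both tropolone rings come from one 5-bromo-4-methoxy-6-methyltropolone: Birch reduction of 2-methylanisole, dibromocarbene addition, oxidative ring expansion (the carbene carbon becomes C–Br, the anisole oxygen the leaving group).
- Left half: catalytic asymmetric alkynylation of methacrolein (carbinol centre), Red-Al, anti-selective hydroboration with B-alkyl Suzuki coupling (methyl centre and C–C bond to the ring), alkoxide ring closure, oxidation to the dienal.
- Ring order: tropolone ring (made once, used twice) → left dihydropyran → right dihydropyran in the key step → fluoride deprotection of both tropolones.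

Key step: step 15

Assumption: O-alkylation of the unsymmetrical bromotropolone is drawn at the oxygen remote from the methoxy group; the other O-alkyl regioisomer would react the same way in every later step and gives the same (tautomeric) tropolone on deprotection.

Abbreviations: SEM = 2-(trimethylsilyl)ethoxymethyl; TBS = tert-butyldimethylsilyl; TES = triethylsilyl; 9-BBN = 9-borabicyclo[3.3.1]nonane; SPhos = 2-dicyclohexylphosphino-2',6'-dimethoxybiphenyl.

**Step 1**
Reactants: 1 2-methylanisole
Product: 2 1-methoxy-2-methylcyclohexa-1,4-diene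
Conditions: Li, NH3 (l), t-BuOH, THF, −78 → −33 °C
Reagents that add atoms: none
Why: Birch reduction protonates the ring ortho and meta to the methoxy group, so both donor substituents stay on one tetrasubstituted enol-ether double bond and an isolated disubstituted alkene remains.

**Step 2**
Reactants: 2 1-methoxy-2-methylcyclohexa-1,4-diene
Product: 3 7,7-dibromo-1-methoxy-6-methylbicyclo[4.1.0]hept-3-ene (racemic)
Conditions: CHBr3, KOt-Bu, pentane, −10 → 0 °C
Reagents that add atoms: bromoform BrC(Br)Br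
Why: Dibromocarbene from α-elimination is electrophilic and should cyclopropanate the electron-rich tetrasubstituted enol-ether alkene in preference to the disubstituted one; the relative configuration is irrelevant because all stereocentres of 3 are destroyed in step 4.

**Step 3**
Reactants: 3 7,7-dibromo-1-methoxy-6-methylbicyclo[4.1.0]hept-3-ene
Product: 4 7,7-dibromo-1-methoxy-6-methylbicyclo[4.1.0]heptane-3,4-diol (cis-diol)
Conditions: OsO4 (2 mol%), N-methylmorpholine N-oxide, acetone/H2O, 23 °C
Reagents that add atoms: osmium tetroxide O=[Os](=O)(=O)=O; N-methylmorpholine N-oxide C[N+]1([O-])CCOCC1; water O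
Why: Catalytic OsO4 syn-dihydroxylation of the only remaining alkene gives the cis-diol, whose facial isomers converge in the next step.

**Step 4**
Reactants: 4 7,7-dibromo-1-methoxy-6-methylbicyclo[4.1.0]heptane-3,4-diol
Product: 6 5-bromo-2-hydroxy-4-methoxy-6-methylcyclohepta-2,4,6-trien-1-one, via cyclopropane-fused 1,2-dione 5 (not isolated)
Conditions: (CF3CO)2O, DMSO, CH2Cl2, −60 °C; then Et3N, −60 → 23 °C
Reagents that add atoms: none
Why: Swern-type oxidation gives the 1,2-dione, whose bis-enol is a norcaradiene that opens by 6π-electrocyclic ring opening and loses HBr to aromatise (the gem-dihalocyclopropane route to tropolones), which places the carbene carbon with its remaining bromine between the methoxy- and methyl-bearing carbons.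

**Step 5**
Reactants: 6 5-bromo-2-hydroxy-4-methoxy-6-methylcyclohepta-2,4,6-trien-1-one
Product: 7 5-bromo-6-methoxy-4-methyl-2-(SEM-oxy)cyclohepta-2,4,6-trien-1-one
Conditions: SEMCl, i-Pr2NEt, CH2Cl2, 0 → 23 °C
Reagents that add atoms: 2-(trimethylsilyl)ethoxymethyl chloride C[Si](C)(C)CCOCCl
Why: The acidic tropolone hydroxyl is O-alkylated under mild base to an acetal-type ether that withstands palladium, organozinc and alkoxide chemistry and is later removed by fluoride.

**Step 6**
Reactants: 8 (2E)-pent-2-en-4-yn-1-ol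
Product: 9 tert-butyldimethyl{[(2E)-pent-2-en-4-yn-1-yl]oxy}silane
Conditions: TBSCl, imidazole, DMF, 0 → 23 °C
Reagents that add atoms: tert-butyldimethylsilyl chloride CC(C)(C)[Si](C)(C)Cl
Why: Standard silylation masks the primary alcohol so that only the terminal alkyne is metalated in the next step.

**Step 7**
Reactants: 9 tert-butyldimethyl{[(2E)-pent-2-en-4-yn-1-yl]oxy}silane; 10 methacrolein
Product: 11 (3R,6E)-8-[(tert-butyldimethylsilyl)oxy]-2-methylocta-1,6-dien-4-yn-3-ol
Conditions: Me2Zn (3 equiv), ProPhenol ligand (10 mol%, the antipode that gives Si-face attack), Ph3P=O (20 mol%), toluene, 4 °C; excess 9 recovered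
Reagents that add atoms: none
Why: Dinuclear zinc–ProPhenol-catalysed enantioselective alkynylation, a method suited to α,β-unsaturated aldehydes, adds the zinc acetylide of 9 in a 1,2-sense and sets the carbinol stereocentre by catalyst control (Si-face delivery corresponds to 3R).

**Step 8**
Reactants: 11 (3R,6E)-8-[(tert-butyldimethylsilyl)oxy]-2-methylocta-1,6-dien-4-yn-3-ol
Product: 12 (3S,4E,6E)-8-[(tert-butyldimethylsilyl)oxy]-2-methylocta-1,4,6-trien-3-ol
Conditions: NaAlH2(OCH2CH2OMe)2 (Red-Al), THF, 0 → 23 °C; aqueous Rochelle salt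
Reagents that add atoms: none
Why: Alkoxide-directed trans-hydroalumination of the propargylic alcohol and protonolysis should give only the E-alkene and leave the stereocentre untouched (the descriptor changes from R to S through the priority rules alone).

**Step 9**
Reactants: 12 (3S,4E,6E)-8-[(tert-butyldimethylsilyl)oxy]-2-methylocta-1,4,6-trien-3-ol; 7 5-bromo-6-methoxy-4-methyl-2-(SEM-oxy)cyclohepta-2,4,6-trien-1-one
Product: 14 5-[(2R,3R,4E,6E)-8-[(tert-butyldimethylsilyl)oxy]-3-hydroxy-2-methylocta-4,6-dien-1-yl]-6-methoxy-4-methyl-2-(SEM-oxy)cyclohepta-2,4,6-trien-1-one, via B-alkyl-9-BBN 13 (not isolated)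
Conditions: 9-BBN (2.2 equiv), THF, 0 → 23 °C; then 7, Pd(OAc)2 (5 mol%), SPhos (10 mol%), K3PO4 (3 M aq.), THF/DMF, 60 °C
Reagents that add atoms: none
Why: 9-BBN hydroborates only the 1,1-disubstituted terminal alkene, anti-Markovnikov and, under allylic-strain control by the neighbouring oxygen-bearing stereocentre, with the anti facial preference documented for uncatalysed 9-BBN on 2-methylallylic alcohols (here 2R,3R), and the primary B-alkyl-9-BBN then undergoes B-alkyl Suzuki–Miyaura coupling with bromide 7.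

**Step 10**
Reactants: 14 (the coupled alcohol from step 9)
Product: 15 (2R,3R)-2-[(1E,3E)-5-(TBS-oxy)penta-1,3-dien-1-yl]-3,5-dimethyl-7-(SEM-oxy)-3,4-dihydrocyclohepta[b]pyran-8(2H)-one
Conditions: KOt-Bu (1.1 equiv), THF, 0 → 23 °C; aqueous NH4Cl
Reagents that add atoms: none
Why: The potassium alkoxide adds to the methoxy-bearing C6 of the tropone (β to the carbonyl) and expels methoxide in a 6-exo addition–elimination (vinylogous transesterification), with retention at the carbinol carbon because its C–O bond is not broken, which gives the trans-2,3-disubstituted dihydropyran (any 15 already formed in step 9 converges here).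

**Step 11**
Reactants: 15 (the silyl ether from step 10)
Product: 16 (2R,3R)-2-[(1E,3E)-5-hydroxypenta-1,3-dien-1-yl]-3,5-dimethyl-7-(SEM-oxy)-3,4-dihydrocyclohepta[b]pyran-8(2H)-one
Conditions: HF·pyridine, pyridine, THF, 0 °C
Reagents that add atoms: none
Why: Buffered HF·pyridine cleaves the primary allylic silyl ether under conditions that should leave the SEM acetal and the dienyl ether intact.

**Step 12**
Reactants: 16 (the dienyl alcohol from step 11)
Product: 17 (2E,4E)-5-[(2R,3R)-3,5-dimethyl-8-oxo-7-(SEM-oxy)-2,3,4,8-tetrahydrocyclohepta[b]pyran-2-yl]penta-2,4-dienal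
Conditions: MnO2, CH2Cl2, 23 °C
Reagents that add atoms: none
Why: MnO2 oxidises the dienylic primary alcohol to the (E,E)-dienal under neutral conditions that should not epimerise the oxygen-bearing stereocentre at the far end of the dienal.

**Step 13**
Reactants: 7 5-bromo-6-methoxy-4-methyl-2-(SEM-oxy)cyclohepta-2,4,6-trien-1-one
Product: 18 5-ethenyl-6-methoxy-4-methyl-2-(SEM-oxy)cyclohepta-2,4,6-trien-1-one
Conditions: CH2=CHBF3K, Pd(OAc)2 (5 mol%), SPhos (10 mol%), Cs2CO3, THF/H2O (10:1), 70 °C
Reagents that add atoms: potassium vinyltrifluoroborate C=C[B-](F)(F)F.[K+]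
Why: Suzuki–Miyaura vinylation of the electron-poor ring bromide, with a bulky biarylphosphine to cope with the two flanking substituents.

**Step 14**
Reactants: 18 5-ethenyl-6-methoxy-4-methyl-2-(SEM-oxy)cyclohepta-2,4,6-trien-1-one
Product: 21 5-{2-[(trimethylsilylmethyl)zincio]ethyl}-6-methoxy-4-methyl-2-(SEM-oxy)cyclohepta-2,4,6-trien-1-one (ether solution used at once), via alkyldiethylborane 19 (not isolated), via dialkylzinc 20 (not isolated)
Conditions: BH3·SMe2/Et3B (gives Et2BH), Et2O, 0 → 23 °C, volatiles removed; Et2Zn, 0 °C, volatiles removed; Zn(CH2SiMe3)2 (1 equiv per dialkylzinc), Et2O, 23 °C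
Reagents that add atoms: diethylzinc CC[Zn]CC; bis(trimethylsilylmethyl)zinc C[Si](C)(C)C[Zn]C[Si](C)(C)C
Why: Anti-Markovnikov hydroboration of the hindered vinyl group, boron–zinc exchange and comproportionation is the standard route to functionalised primary alkylzinc reagents with one non-transferable group, and the strongly delocalised vinylogous-ester carbonyl of the dialkoxytropone is expected to resist dialkylboranes and dialkylzincs.

**Step 15**
Reactants: 21 (the mixed alkylzinc from step 14, 1.5 equiv); 17 (the left-half dienal)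
Product: 23 (2R,3R)-3,5-dimethyl-2-[(1E,3E)-4-[(2R)-5-methyl-8-oxo-7-(SEM-oxy)-2,3,4,8-tetrahydrocyclohepta[b]pyran-2-yl]buta-1,3-dien-1-yl]-7-(SEM-oxy)-3,4-dihydrocyclohepta[b]pyran-8(2H)-one, via secondary alkoxide 22 (not isolated)
Conditions: Ti(OiPr)4 (2 equiv), (1S,2S)-N,N'-bis(trifluoromethanesulfonyl)cyclohexane-1,2-diamine (8 mol%), toluene/Et2O, −20 °C; then KOt-Bu (3 equiv), THF, −20 → 23 °C
Reagents that add atoms: none
Why: The titanium bis(sulfonamide) complex activates the aldehyde of 17 and transfers the 2-(tropon-5-yl)ethyl group of 21 in a 1,2-sense, which forms the bond between the zinc-bearing CH2 and the aldehyde carbon; once KOt-Bu is added, the alkoxide adds to the methoxy-bearing C6 of its own tropone ring (β to the ring carbonyl) and expels methoxide, which forms the O–C(ring) bond. The closest known reaction types are the titanium/bis(sulfonamide)-catalysed enantioselective addition of functionalised dialkylzincs to α,β-unsaturated aldehydes and the alkoxide addition–elimination on an alkoxytropone already used in step 10. The dihydropyran closes in a 6-exo-trig addition–elimination mode and no other ring is formed. The single new stereocentre (2R of the right-hand ring) is set by the catalyst: the (1S,2S) ligand is the antipode of the one that gives S alcohols, so the alkyl group should go to the Re face, and the centre is not touched in the ring closure because its C–O bond stays intact. The step needs 1,2- rather than 1,4- or 1,6-addition to the dienal (titanium-mediated dialkylzinc additions to enals are 1,2-selective), reaction at the aldehyde rather than at the vinylogous-ester carbons of the two tropone rings (organozincs do not add to these), and closure only at C6 (the only leaving-group-bearing carbon within reach of a six-membered transition state).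

**Step 16**
Reactants: 23 (the bis-SEM ether from step 15)
Product: 24 (2R,3R)-8-hydroxy-2-[(1E,3E)-4-[(2R)-8-hydroxy-5-methyl-7-oxo-2,3,4,7-tetrahydrocyclohepta[b]pyran-2-yl]buta-1,3-dien-1-yl]-3,5-dimethyl-3,4-dihydrocyclohepta[b]pyran-7(2H)-one (CNP0332980.1)
Conditions: Bu4NF (6 equiv), THF/DMPU, 23 → 45 °C; pH 6 phosphate buffer
Reagents that add atoms: none
Why: Fluoride attacks silicon and fragments each SEM acetal to Me3SiF, ethene, formaldehyde and the tropolonate, a non-acidic and non-reductive deprotection that should spare the dienyl ethers and the diene and release both tropolones as their rapidly equilibrating tautomers.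

**Compound list**
1 | 2-methylanisole | COc1ccccc1C | starting material
2 | 1-methoxy-2-methylcyclohexa-1,4-diene | COC1=C(C)CC=CC1 | intermediate
3 | 7,7-dibromo-1-methoxy-6-methylbicyclo[4.1.0]hept-3-ene (racemic) | COC12CC=CCC1(C)C2(Br)Br | intermediate
4 | 7,7-dibromo-1-methoxy-6-methylbicyclo[4.1.0]heptane-3,4-diol (cis-diol) | COC12CC(O)C(O)CC1(C)C2(Br)Br | intermediate
5 | 7,7-dibromo-1-methoxy-6-methylbicyclo[4.1.0]heptane-3,4-dione | COC12CC(=O)C(=O)CC1(C)C2(Br)Br | intermediate
6 | 5-bromo-2-hydroxy-4-methoxy-6-methylcyclohepta-2,4,6-trien-1-one | O=C1C(O)=CC(OC)=C(Br)C(C)=C1 | intermediate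
7 | 5-bromo-6-methoxy-4-methyl-2-{[2-(trimethylsilyl)ethoxy]methoxy}cyclohepta-2,4,6-trien-1-one | O=C1C=C(OC)C(Br)=C(C)C=C1OCOCC[Si](C)(C)C | intermediate
8 | (2E)-pent-2-en-4-yn-1-ol | C#C/C=C/CO | starting material
9 | tert-butyldimethyl{[(2E)-pent-2-en-4-yn-1-yl]oxy}silane | C#C/C=C/CO[Si](C)(C)C(C)(C)C | intermediate
10 | methacrolein (2-methylprop-2-enal) | C=C(C)C=O | starting material
11 | (3R,6E)-8-[(tert-butyldimethylsilyl)oxy]-2-methylocta-1,6-dien-4-yn-3-ol | C=C(C)[C@H](C#C/C=C/CO[Si](C)(C)C(C)(C)C)O | intermediate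
12 | (3S,4E,6E)-8-[(tert-butyldimethylsilyl)oxy]-2-methylocta-1,4,6-trien-3-ol | C=C(C)[C@H](/C=C/C=C/CO[Si](C)(C)C(C)(C)C)O | intermediate
13 | anti B-alkyl-9-BBN from 12 (boron on the new CH2; the hydroxyl carried as its 9-BBN borinate) | C(B1C2CCCC1CCC2)[C@@H](C)[C@H](/C=C/C=C/CO[Si](C)(C)C(C)(C)C)OB1C2CCCC1CCC2 | intermediate
14 | 5-[(2R,3R,4E,6E)-8-[(tert-butyldimethylsilyl)oxy]-3-hydroxy-2-methylocta-4,6-dien-1-yl]-6-methoxy-4-methyl-2-(SEM-oxy)cyclohepta-2,4,6-trien-1-one | O=C1C=C(OC)C(C[C@@H](C)[C@H](/C=C/C=C/CO[Si](C)(C)C(C)(C)C)O)=C(C)C=C1OCOCC[Si](C)(C)C | intermediate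
15 | (2R,3R)-2-[(1E,3E)-5-(TBS-oxy)penta-1,3-dien-1-yl]-3,5-dimethyl-7-(SEM-oxy)-3,4-dihydrocyclohepta[b]pyran-8(2H)-one | CC1=C2C[C@@H](C)[C@H](/C=C/C=C/CO[Si](C)(C)C(C)(C)C)OC2=CC(=O)C(OCOCC[Si](C)(C)C)=C1 | intermediate
16 | (2R,3R)-2-[(1E,3E)-5-hydroxypenta-1,3-dien-1-yl]-3,5-dimethyl-7-(SEM-oxy)-3,4-dihydrocyclohepta[b]pyran-8(2H)-one | CC1=C2C[C@@H](C)[C@H](/C=C/C=C/CO)OC2=CC(=O)C(OCOCC[Si](C)(C)C)=C1 | intermediate
17 | (2E,4E)-5-[(2R,3R)-3,5-dimethyl-8-oxo-7-(SEM-oxy)-2,3,4,8-tetrahydrocyclohepta[b]pyran-2-yl]penta-2,4-dienal | CC1=C2C[C@@H](C)[C@H](/C=C/C=C/C=O)OC2=CC(=O)C(OCOCC[Si](C)(C)C)=C1 | intermediate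
18 | 5-ethenyl-6-methoxy-4-methyl-2-(SEM-oxy)cyclohepta-2,4,6-trien-1-one | O=C1C=C(OC)C(C=C)=C(C)C=C1OCOCC[Si](C)(C)C | intermediate
19 | 5-[2-(diethylboranyl)ethyl]-6-methoxy-4-methyl-2-(SEM-oxy)cyclohepta-2,4,6-trien-1-one | CCB(CC)CCC1=C(C)C=C(OCOCC[Si](C)(C)C)C(=O)C=C1OC | intermediate
20 | bis{2-[6-methoxy-4-methyl-1-oxo-2-(SEM-oxy)cyclohepta-2,4,6-trien-5-yl]ethyl}zinc | O=C1C=C(OC)C(CC[Zn]CCC2=C(C)C=C(OCOCC[Si](C)(C)C)C(=O)C=C2OC)=C(C)C=C1OCOCC[Si](C)(C)C | intermediate
21 | 5-{2-[(trimethylsilylmethyl)zincio]ethyl}-6-methoxy-4-methyl-2-(SEM-oxy)cyclohepta-2,4,6-trien-1-one | C[Si](C)(C)C[Zn]CCC1=C(C)C=C(OCOCC[Si](C)(C)C)C(=O)C=C1OC | intermediate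
22 | 5-[(3R,4E,6E)-7-[(2R,3R)-3,5-dimethyl-8-oxo-7-(SEM-oxy)-2,3,4,8-tetrahydrocyclohepta[b]pyran-2-yl]-3-hydroxyhepta-4,6-dien-1-yl]-6-methoxy-4-methyl-2-(SEM-oxy)cyclohepta-2,4,6-trien-1-one (formed as its metal alkoxide; drawn as the alcohol) | CC1=C2C[C@@H](C)[C@H](/C=C/C=C/[C@H](O)CCC3=C(C)C=C(OCOCC[Si](C)(C)C)C(=O)C=C3OC)OC2=CC(=O)C(OCOCC[Si](C)(C)C)=C1 | intermediate
23 | (2R,3R)-3,5-dimethyl-2-[(1E,3E)-4-[(2R)-5-methyl-8-oxo-7-(SEM-oxy)-2,3,4,8-tetrahydrocyclohepta[b]pyran-2-yl]buta-1,3-dien-1-yl]-7-(SEM-oxy)-3,4-dihydrocyclohepta[b]pyran-8(2H)-one | CC1=C2C[C@@H](C)[C@H](/C=C/C=C/[C@H]3CCC4=C(C)C=C(OCOCC[Si](C)(C)C)C(=O)C=C4O3)OC2=CC(=O)C(OCOCC[Si](C)(C)C)=C1 | intermediate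
24 | (2R,3R)-8-hydroxy-2-[(1E,3E)-4-[(2R)-8-hydroxy-5-methyl-7-oxo-2,3,4,7-tetrahydrocyclohepta[b]pyran-2-yl]buta-1,3-dien-1-yl]-3,5-dimethyl-3,4-dihydrocyclohepta[b]pyran-7(2H)-one (CNP0332980.1) | Cc1cc(=O)c(O)cc2c1C[C@@H](C)[C@H](/C=C/C=C/[C@H]1CCc3c(C)cc(=O)c(O)cc3O1)O2 | target

**Step count and risks**

Total step count: 16. Longest linear sequence: 11 steps (steps 1–5, 9–12, 15, 16).

Steps most likely to fail:

1. Step 15. The basic tropone carbonyls of both partners may displace the sulfonamide ligand from titanium and erode the facial selectivity. In the alkoxide-rich medium the ring closure may stall, or isopropoxide or tert-butoxide may exchange the SEM-oxy group on the ring. The fallback builds the same ring in separate, known operations. It sets out from 17: enantioselective vinylation of the aldehyde (divinylzinc with a chiral β-amino alcohol catalyst, Re-face delivery) should give (2R,3R)-2-[(1E,3E,5R)-5-hydroxyhepta-1,3,6-trien-1-yl]-3,5-dimethyl-7-(SEM-oxy)-3,4-dihydrocyclohepta[b]pyran-8(2H)-one F1. Carbonyl-tolerant hydroboration of its terminal vinyl group (pinacolborane, [Ir(cod)Cl]2, 1,2-bis(diphenylphosphino)ethane) should give the primary pinacol boronate F2. B-alkyl Suzuki–Miyaura coupling of F2 with 7 (Pd(OAc)2, RuPhos, K3PO4) comes back to the route at 22, which is closed with KOt-Bu as in step 10 to give 23.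

2. Step 14. The dialkylborane may bind to or reduce the tropone carbonyl faster than it hydroborates the hindered vinyl group, and Et2Zn may transfer ethyl groups to the ring. The fallback sets out from 18 and avoids both reagents. Iridium-catalysed hydroboration with pinacolborane should give 6-methoxy-4-methyl-5-[2-(4,4,5,5-tetramethyl-1,3,2-dioxaborolan-2-yl)ethyl]-2-(SEM-oxy)cyclohepta-2,4,6-trien-1-one F3. Oxidation with NaBO3·4H2O gives 5-(2-hydroxyethyl)-6-methoxy-4-methyl-2-(SEM-oxy)cyclohepta-2,4,6-trien-1-one F4, and I2/PPh3/imidazole gives 5-(2-iodoethyl)-6-methoxy-4-methyl-2-(SEM-oxy)cyclohepta-2,4,6-trien-1-one F5. Direct insertion of zinc dust (LiCl, THF) and treatment with Me3SiCH2Li at −78 °C comes back to the route at 21.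

3. Step 9. Facial selectivity in the hydroboration may be modest because the dienyl group is a smaller allylic substituent than the alkyl groups for which the anti preference is established. Transmetalation to the doubly flanked bromide may also be slow enough for protodebromination to compete. The fallback sets out from 12, separates stereocontrol from coupling and changes the coupling type. Silylation gives triethylsilyl ether F6. Hydroboration with 9-BBN and oxidation (NaBO3) gives (2R,3R,4E,6E)-8-(TBS-oxy)-2-methyl-3-(TES-oxy)octa-4,6-dien-1-ol F7, at which stage the minor diastereomer can be removed. I2/PPh3/imidazole gives the primary iodide F8. Zinc insertion (Zn, LiCl) and Negishi coupling with 7 (Pd(OAc)2, SPhos) give the TES ether of 14, F9. Selective removal of the secondary TES group (pyridinium p-toluenesulfonate, MeOH, 0 °C) comes back to the route at 14.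

Further compounds
F1 | step 15 | (2R,3R)-2-[(1E,3E,5R)-5-hydroxyhepta-1,3,6-trien-1-yl]-3,5-dimethyl-7-(SEM-oxy)-3,4-dihydrocyclohepta[b]pyran-8(2H)-one | CC1=C2C[C@@H](C)[C@H](/C=C/C=C/[C@H](O)C=C)OC2=CC(=O)C(OCOCC[Si](C)(C)C)=C1
F2 | step 15 | (2R,3R)-2-[(1E,3E,5R)-5-hydroxy-7-(4,4,5,5-tetramethyl-1,3,2-dioxaborolan-2-yl)hepta-1,3-dien-1-yl]-3,5-dimethyl-7-(SEM-oxy)-3,4-dihydrocyclohepta[b]pyran-8(2H)-one | CC1=C2C[C@@H](C)[C@H](/C=C/C=C/[C@H](O)CCB3OC(C)(C)C(C)(C)O3)OC2=CC(=O)C(OCOCC[Si](C)(C)C)=C1
F3 | step 14 | 6-methoxy-4-methyl-5-[2-(4,4,5,5-tetramethyl-1,3,2-dioxaborolan-2-yl)ethyl]-2-(SEM-oxy)cyclohepta-2,4,6-trien-1-one | O=C1C=C(OC)C(CCB2OC(C)(C)C(C)(C)O2)=C(C)C=C1OCOCC[Si](C)(C)C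
F4 | step 14 | 5-(2-hydroxyethyl)-6-methoxy-4-methyl-2-(SEM-oxy)cyclohepta-2,4,6-trien-1-one | O=C1C=C(OC)C(CCO)=C(C)C=C1OCOCC[Si](C)(C)C
F5 | step 14 | 5-(2-iodoethyl)-6-methoxy-4-methyl-2-(SEM-oxy)cyclohepta-2,4,6-trien-1-one | O=C1C=C(OC)C(CCI)=C(C)C=C1OCOCC[Si](C)(C)C
F6 | step 9 | (3S,4E,6E)-8-(TBS-oxy)-2-methyl-3-(TES-oxy)octa-1,4,6-triene (triethylsilyl ether of 12) | C=C(C)[C@H](/C=C/C=C/CO[Si](C)(C)C(C)(C)C)O[Si](CC)(CC)CC
F7 | step 9 | (2R,3R,4E,6E)-8-(TBS-oxy)-2-methyl-3-(TES-oxy)octa-4,6-dien-1-ol | OC[C@@H](C)[C@H](/C=C/C=C/CO[Si](C)(C)C(C)(C)C)O[Si](CC)(CC)CC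
F8 | step 9 | (2S,3R,4E,6E)-1-iodo-2-methyl-8-(TBS-oxy)-3-(TES-oxy)octa-4,6-diene (same spatial arrangement as F7) | IC[C@@H](C)[C@H](/C=C/C=C/CO[Si](C)(C)C(C)(C)C)O[Si](CC)(CC)CC
F9 | step 9 | 5-[(2R,3R,4E,6E)-8-(TBS-oxy)-2-methyl-3-(TES-oxy)octa-4,6-dien-1-yl]-6-methoxy-4-methyl-2-(SEM-oxy)cyclohepta-2,4,6-trien-1-one | O=C1C=C(OC)C(C[C@@H](C)[C@H](/C=C/C=C/CO[Si](C)(C)C(C)(C)C)O[Si](CC)(CC)CC)=C(C)C=C1OCOCC[Si](C)(C)C
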